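**Numbering and assumptions**

- Cembrane numbering is used throughout: C1 is the ring CH bearing the C15(=C16H2)–C17O2H unit, then C2 (CH2), C3 (OAc), C4 (C18 methyl, OH), C5, C6, C7 (OH), C8 (C19 methyl, ring O), C9, C10, C11 (ring O), C12 (C20 methyl, OH), C13, C14. The target is (1R,3R,4S,7S,8R,11S,12R), with a cis-2,5-tetrahydrofuran.
- Assumption: (R)-(−)-lavandulol is bought as the single enantiomer; if not, it is obtained by lipase resolution of the cheap racemate.
- CIP label at C7 reads R while C6 carries sulfur (compounds 6–8 and 11–15); the geometry is unchanged.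

## Retrosynthetic overview

1. Target ⇐ macrocyclic diene 16: late C3/C4 anti-dioxygenation (Shi epoxidation, Markovnikov hydrolysis, acetylation) and isopropenyl → acrylic acid.
2. The 14-membered carbocycle is closed last at C5–C6: a C6 α-sulfonyl carbanion alkylates a C5 allylic chloride.
3. C13–C14 is made by Cu-catalysed opening of a C12–C13 epoxide with (R)-lavandulyl Grignard; lavandulol supplies C1 (stereocentre), C2–C5, C14 and C15–C18.
4. The THF ring and the C7/C8/C11/C12 stereotetrad come from geranyl acetate: two-directional Sharpless epoxidation, then the proposed base-catalysed Payne-initiated epoxide relay.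
5. Ring order: THF first, carbocycle second.

## Route

**Step 1**
Reactants: 1 geranyl acetate
Product: 2 (2E,6E)-8-hydroxygeranyl acetate
Conditions: SeO2 (0.2 eq), t-BuOOH, salicylic acid (cat.), CH2Cl2, rt; then NaBH4, MeOH, 0 °C
Reagents that add atoms: selenium dioxide O=[Se]=O / tert-butyl hydroperoxide CC(C)(C)OO (one O)
Why: Riley allylic oxidation (ene then [2,3]-shift) is selective for the (E)-methyl of the electron-rich terminal alkene, the allylic-acetate alkene being deactivated; NaBH4 returns any over-oxidised enal.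

**Step 2**
Reactants: 2
Product: 3 (2E,6E)-2,6-dimethylocta-2,6-diene-1,8-diol
Conditions: K2CO3, MeOH, rt
Reagents that add atoms: none
Why: Simple acetate methanolysis; nothing else is base-sensitive.

**Step 3**
Reactants: 3
Product: 4 (2R,3R,6R,7R)-2,3:6,7-diepoxy-2,6-dimethyloctane-1,8-diol (C6-OH, 7R,8R-epoxide, 11R,12R-epoxide, C13-OH)
Conditions: Ti(OiPr)4, D-(−)-DET, t-BuOOH, 4 Å MS, CH2Cl2, −25 °C
Reagents that add atoms: tert-butyl hydroperoxide CC(C)(C)OO (two O)
Why: Two-directional Sharpless asymmetric epoxidation; D-(−)-tartrate delivers oxygen to the same face of both allylic alcohols (the face giving (2R,3R)-epoxygeraniol), setting all four centres under reagent control.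

**Step 4 (proposed new step)**
Reactants: 4
Product: 5 (2R)-2-{(2S,5R)-5-methyl-5-[(2S)-oxiran-2-yl]oxolan-2-yl}propane-1,2-diol (C6–C7 epoxide 7S; THF 8R,11S; 12R-OH; C13-OH)
Conditions: KOt-Bu (0.2 eq), t-BuOH–THF (1:1), 0.03 M, 0 → 25 °C
Reagents that add atoms: none (isomerisation)
Why: Proposed new method: an anionic "epoxide relay" in which the C6 alkoxide undergoes reversible Payne transposition (3-exo attack at secondary C7, inversion R→S), the unmasked C8 alkoxide then closes irreversibly 5-exo onto secondary C11 (inversion R→S) to form the cis-THF and release the C12 alkoxide that turns over the base, C8 and C12 being retained; both SN2 events are exo at secondary carbons, whereas initiation from the C13 end would need two attacks at fully substituted epoxide carbons, so the cascade should self-sort; the closest known reactions are the Payne rearrangement with in situ trapping and base-mediated 5-exo hydroxy-epoxide cyclisations.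

**Step 5**
Reactants: 5
Product: 6 (2R)-2-{(2S,5R)-5-[(1R)-1-hydroxy-2-(phenylsulfanyl)ethyl]-5-methyloxolan-2-yl}propane-1,2-diol
Conditions: PhSH, K2CO3, MeOH, rt
Reagents that add atoms: thiophenol Sc1ccccc1
Why: SN2 thiolate opening at the unhindered terminal carbon C6 leaves the C7–O bond, and so its configuration, untouched, and installs a Grignard-inert precursor of the later C6 nucleophile.

**Step 6**
Reactants: 6
Product: 7 C13 mono-tosylate of 6
Conditions: TsCl (1.05 eq), Bu2SnO (5 mol %), Et3N, CH2Cl2, 0 °C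
Reagents that add atoms: tosyl chloride Cc1ccc(cc1)S(Cl)(=O)=O
Why: Stannylene-mediated sulfonylation is selective for the primary OH of the terminal 1,2-diol; the isolated secondary C7-OH and tertiary C12-OH do not react.

**Step 7**
Reactants: 7
Product: 8 (1R)-1-{(2R,5S)-2-methyl-5-[(2R)-2-methyloxiran-2-yl]oxolan-2-yl}-2-(phenylsulfanyl)ethan-1-ol (C12–C13 epoxide)
Conditions: K2CO3, MeOH, 0 °C → rt
Reagents that add atoms: none
Why: Intramolecular Williamson (3-exo-tet) closure by the C12 alkoxide keeps the C12–O bond, so C12 stays R.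

**Step 8**
Reactants: 9 (R)-lavandulol
Product: 10 (3R)-3-(bromomethyl)-2,6-dimethylhepta-1,5-diene ((R)-lavandulyl bromide)
Conditions: CBr4, PPh3, CH2Cl2, 0 °C
Reagents that add atoms: carbon tetrabromide BrC(Br)(Br)Br (Br)
Why: Appel bromination of the primary alcohol does not touch the β-stereocentre (future C1) or the alkenes.

**Step 9**
Reactants: 8 and 10
Product: 11 (2R,5R)-2-{(2S,5R)-5-[(1R)-1-hydroxy-2-(phenylsulfanyl)ethyl]-5-methyloxolan-2-yl}-8-methyl-5-(prop-1-en-2-yl)non-7-en-2-ol (C13–C14 bond formed; C12-OH)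
Conditions: 10 (2.5 eq), Mg, THF, 0 °C, used at once; then CuI (10 mol %), 8, THF, −30 → 0 °C
Reagents that add atoms: none besides 8 and 10
Why: Cu-catalysed Grignard opening of the 2,2-disubstituted epoxide occurs at the CH2 terminus (C13), leaving the C12 carbinol configuration intact; the first equivalent of Grignard is consumed by C7-OH and the thioether is inert.

**Step 10**
Reactants: 11
Product: 12 the corresponding phenyl sulfone
Conditions: (NH4)6Mo7O24·4H2O (cat.), 30 % H2O2, EtOH, 0 °C → rt
Reagents that add atoms: hydrogen peroxide OO (two O)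
Why: Molybdate-catalysed sulfide → sulfone oxidation is chemoselective over the trisubstituted and 1,1-disubstituted alkenes.

**Step 11**
Reactants: 12
Product: 13 (2E,5R,8R)-8-{(2S,5R)-5-[(1R)-1-hydroxy-2-(phenylsulfonyl)ethyl]-5-methyloxolan-2-yl}-2-methyl-5-(prop-1-en-2-yl)non-2-ene-1,8-diol (C5-OH)
Conditions: SeO2 (0.3 eq), t-BuOOH, salicylic acid (cat.), CH2Cl2, rt; then NaBH4, MeOH
Reagents that add atoms: selenium dioxide O=[Se]=O / tert-butyl hydroperoxide CC(C)(C)OO (one O)
Why: Riley oxidation of the prenyl terminus gives the (E)-allylic alcohol, fixing the 3E geometry; the less nucleophilic isopropenyl group reacts much more slowly.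

**Step 12**
Reactants: 13
Product: 14 the (E)-allylic chloride at C5
Conditions: NCS, Me2S, CH2Cl2, −20 → 0 °C
Reagents that add atoms: N-chlorosuccinimide ClN1C(=O)CCC1=O (Cl)
Why: Corey–Kim chlorination converts only the allylic primary alcohol, without allylic transposition, and leaves the secondary and tertiary alcohols alone.

**Step 13**
Reactants: 14
Product: 15 (1R,3E,7R,8R,11S,12R)-8,11-epoxy-6-(phenylsulfonyl)cembra-3,15-diene-7,12-diol (C6 epimers)
Conditions: LDA (3.3 eq), THF–DMPU, −78 → −20 °C, syringe-pump addition, 2 mM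
Reagents that add atoms: none
Why: Intramolecular SN2 alkylation of the β-oxido α-sulfonyl carbanion (the O-lithiated β-hydroxy sulfone does not eliminate) on the primary allylic chloride closes the ring at C5–C6, the classical carbanion/allylic halide macrocyclisation used for cembranoids.

**Step 14**
Reactants: 15
Product: 16 (1R,3E,7S,8R,11S,12R)-8,11-epoxycembra-3,15-diene-7,12-diol
Conditions: Na(Hg) (6 %), Na2HPO4, MeOH–THF, −20 °C
Reagents that add atoms: none
Why: Reductive desulfonylation; with a free (unacylated) β-hydroxyl, C–S cleavage and protonation dominate over Julia-type elimination, and the homoallylic position means the alkene cannot migrate.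

**Step 15**
Reactants: 16
Product: 17 the 7-O-TBS ether of 16
Conditions: TBSOTf (1.1 eq), 2,6-lutidine, CH2Cl2, −78 °C
Reagents that add atoms: TBS triflate CC(C)(C)[Si](C)(C)OS(=O)(=O)C(F)(F)F
Why: The secondary C7-OH silylates in preference to tertiary C12-OH; masking it prevents 5-exo attack on the coming C3–C4 epoxide and distinguishes it from C3-OH.

**Step 16**
Reactants: 17
Product: 18 (1R,3R,4R,7S,8R,11S,12R)-7-(TBS-oxy)-3,4:8,11-diepoxycembr-15-en-12-ol
Conditions: D-fructose-derived Shi ketone (0.3 eq), Oxone, K2CO3, Bu4NHSO4, MeCN–DMM / pH 10.5 buffer, 0 °C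
Reagents that add atoms: potassium peroxymonosulfate OOS(=O)(=O)[O-].[K+] (one O)
Why: Shi epoxidation converts the (E)-trisubstituted alkene to the (3R,4R)-epoxide under catalyst control (spiro transition state) and spares the 1,1-disubstituted isopropenyl group, a poor substrate.

**Step 17**
Reactants: 18
Product: 19 (1R,3R,4S,7S,8R,11S,12R)-7-(TBS-oxy)-8,11-epoxycembr-15-ene-3,4,12-triol
Conditions: HClO4 (5 mol %), THF–H2O (3:1), 0 °C
Reagents that add atoms: water O
Why: Acid-catalysed hydrolysis opens the trisubstituted epoxide at tertiary C4 with inversion (4R→4S) while C3 keeps its oxygen (3R), giving the required anti diol; the secondary TBS ether survives brief dilute acid.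

**Step 18**
Reactants: 19
Product: 20 the 3-O-acetate of 19
Conditions: Ac2O (1.2 eq), pyridine, DMAP (cat.), CH2Cl2, 0 °C
Reagents that add atoms: acetic anhydride CC(=O)OC(C)=O
Why: C3-OH is the only secondary hydroxyl left (C4 and C12 are tertiary, C7 is silylated), so acetylation is site-selective.

**Step 19**
Reactants: 20
Product: 21 the C17 allylic alcohol (isopropenyl CH3 → CH2OH)
Conditions: SeO2 (0.5 eq), t-BuOOH, salicylic acid (cat.), CH2Cl2, rt
Reagents that add atoms: selenium dioxide O=[Se]=O / tert-butyl hydroperoxide CC(C)(C)OO (one O)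
Why: Riley oxidation of the only remaining alkene, with hydrogen abstraction from CH3 preferred over the hindered C1 methine; acetate, silyl ether and tertiary alcohols tolerate the conditions.

**Step 20**
Reactants: 21
Product: 22 the C17 enal (2-substituted acrolein)
Conditions: Dess–Martin periodinane, NaHCO3, CH2Cl2, 0 °C
Reagents that add atoms: none
Why: Only the primary allylic alcohol can be oxidised (the other free hydroxyls are tertiary); C1 is not epimerised under buffered conditions.

**Step 21**
Reactants: 22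
Product: 23 7-O-TBS acid (target with C7-OTBS)
Conditions: NaClO2, NaH2PO4, 2-methyl-2-butene, t-BuOH–H2O, 0 °C → rt
Reagents that add atoms: sodium chlorite [Na+].[O-]Cl=O (one O)
Why: Pinnick oxidation converts the enal to the α-substituted acrylic acid without touching the acetate or the alkene.

**Step 22**
Reactants: 23
Product: 24 target
Conditions: HF·pyridine, THF, 0 °C → rt
Reagents that add atoms: none
Why: Acidic fluoride desilylation frees C7-OH without hydrolysing or migrating the C3 acetate.

## Compound list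

1 | geranyl acetate | CC(C)=CCC/C(C)=C/COC(C)=O | starting material
2 | (2E,6E)-8-hydroxygeranyl acetate | OC/C(C)=C/CC/C(C)=C/COC(C)=O | intermediate
3 | (2E,6E)-2,6-dimethylocta-2,6-diene-1,8-diol | OC/C(C)=C/CC/C(C)=C/CO | intermediate
4 | (2R,3R,6R,7R)-2,3:6,7-diepoxy-2,6-dimethyloctane-1,8-diol | OC[C@H]1O[C@]1(C)CC[C@H]1O[C@]1(C)CO | intermediate
5 | (2R)-2-{(2S,5R)-5-methyl-5-[(2S)-oxiran-2-yl]oxolan-2-yl}propane-1,2-diol | C1O[C@@H]1[C@@]2(C)CC[C@H](O2)[C@](C)(O)CO | intermediate
6 | (2R)-2-{(2S,5R)-5-[(1R)-1-hydroxy-2-(phenylsulfanyl)ethyl]-5-methyloxolan-2-yl}propane-1,2-diol | OC[C@@](C)(O)[C@@H]1CC[C@@](C)(O1)[C@@H](O)CSc2ccccc2 | intermediate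
7 | primary (C13) tosylate of 6 | Cc1ccc(cc1)S(=O)(=O)OC[C@@](C)(O)[C@@H]2CC[C@@](C)(O2)[C@@H](O)CSc3ccccc3 | intermediate
8 | (1R)-1-{(2R,5S)-2-methyl-5-[(2R)-2-methyloxiran-2-yl]oxolan-2-yl}-2-(phenylsulfanyl)ethan-1-ol | C1O[C@@]1(C)[C@@H]2CC[C@@](C)(O2)[C@@H](O)CSc3ccccc3 | intermediate
9 | (R)-lavandulol, (2R)-5-methyl-2-(prop-1-en-2-yl)hex-4-en-1-ol | CC(C)=CC[C@@H](CO)C(C)=C | starting material
10 | (R)-lavandulyl bromide | CC(C)=CC[C@@H](CBr)C(C)=C | intermediate
11 | seco-cembrane sulfide (C13–C14 joined; 12R-OH, 7-OH, C6-SPh) | C=C(C)[C@@H](CC=C(C)C)CC[C@@](C)(O)[C@@H]1CC[C@@](C)(O1)[C@@H](O)CSc2ccccc2 | intermediate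
12 | sulfone of 11 | C=C(C)[C@@H](CC=C(C)C)CC[C@@](C)(O)[C@@H]1CC[C@@](C)(O1)[C@@H](O)CS(=O)(=O)c2ccccc2 | intermediate
13 | (E)-C5 allylic alcohol of 12 | C=C(C)[C@@H](C/C=C(\C)CO)CC[C@@](C)(O)[C@@H]1CC[C@@](C)(O1)[C@@H](O)CS(=O)(=O)c2ccccc2 | intermediate
14 | (E)-C5 allylic chloride | C=C(C)[C@@H](C/C=C(\C)CCl)CC[C@@](C)(O)[C@@H]1CC[C@@](C)(O1)[C@@H](O)CS(=O)(=O)c2ccccc2 | intermediate
15 | (1R,3E,7R,8R,11S,12R)-8,11-epoxy-6-(phenylsulfonyl)cembra-3,15-diene-7,12-diol (C6 epimers) | C=C(C)[C@@H]1CC[C@@](C)(O)[C@@H]2CC[C@@](C)(O2)[C@@H](O)C(S(=O)(=O)c3ccccc3)C/C(C)=C/C1 | intermediate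
16 | (1R,3E,7S,8R,11S,12R)-8,11-epoxycembra-3,15-diene-7,12-diol | C=C(C)[C@@H]1CC[C@@](C)(O)[C@@H]2CC[C@@](C)(O2)[C@@H](O)CC/C(C)=C/C1 | intermediate
17 | 7-O-TBS ether of 16 | C=C(C)[C@@H]1CC[C@@](C)(O)[C@@H]2CC[C@@](C)(O2)[C@@H](O[Si](C)(C)C(C)(C)C)CC/C(C)=C/C1 | intermediate
18 | (3R,4R)-3,4-epoxide of 17 | C=C(C)[C@@H]1CC[C@@](C)(O)[C@@H]2CC[C@@](C)(O2)[C@@H](O[Si](C)(C)C(C)(C)C)CC[C@@]3(C)O[C@@H]3C1 | intermediate
19 | (3R,4S)-3,4-diol (7-OTBS, 12-OH) | C=C(C)[C@@H]1CC[C@@](C)(O)[C@@H]2CC[C@@](C)(O2)[C@@H](O[Si](C)(C)C(C)(C)C)CC[C@](C)(O)[C@H](O)C1 | intermediate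
20 | 3-O-acetate of 19 | C=C(C)[C@@H]1CC[C@@](C)(O)[C@@H]2CC[C@@](C)(O2)[C@@H](O[Si](C)(C)C(C)(C)C)CC[C@](C)(O)[C@H](OC(C)=O)C1 | intermediate
21 | C17 allylic alcohol | C=C(CO)[C@@H]1CC[C@@](C)(O)[C@@H]2CC[C@@](C)(O2)[C@@H](O[Si](C)(C)C(C)(C)C)CC[C@](C)(O)[C@H](OC(C)=O)C1 | intermediate
22 | C17 enal | C=C(C=O)[C@@H]1CC[C@@](C)(O)[C@@H]2CC[C@@](C)(O2)[C@@H](O[Si](C)(C)C(C)(C)C)CC[C@](C)(O)[C@H](OC(C)=O)C1 | intermediate
23 | 7-O-TBS derivative of the target | C=C(C(=O)O)[C@@H]1CC[C@@](C)(O)[C@@H]2CC[C@@](C)(O2)[C@@H](O[Si](C)(C)C(C)(C)C)CC[C@](C)(O)[C@H](OC(C)=O)C1 | intermediate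
24 | (1R,3R,4S,7S,8R,11S,12R)-3-acetoxy-8,11-epoxy-4,7,12-trihydroxycembr-15(16)-en-17-oic acid | C=C(C(=O)O)[C@@H]1CC[C@@](C)(O)[C@@H]2CC[C@@](C)(O2)[C@@H](O)CC[C@](C)(O)[C@H](OC(C)=O)C1 | target

## Totals and risk

- Total steps: 22.
- Longest linear sequence: 21 (steps 1–7, then 9–22, from geranyl acetate).

Three steps most likely to fail:

1. **Step 4 (proposed epoxide relay).** The risks are slow Payne turnover, competing 6-endo closure or oligomerisation of the epoxy-diol. Fallback (known chemistry): use the enantiomeric L-(+)-DET series on C13/C6-differentiated material and run the Markovnikov-matched acid cascade. A C13 tert-butyl carbonate opens the C11–C12 epoxide at C12 with BF3·OEt2 (inversion, cyclic carbonate), and the freed C11-OH closes 5-exo at C8 (inversion). This gives the same 7S,8R,11S,12R tetrad; carbonate methanolysis, tosylation and base then converge on 8.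

2. **Step 13 (macrocyclisation at C5–C6).** The risks are oligomerisation, O-alkylation and retro-aldol of the β-oxido sulfone. Fallback: reverse the order of the two C–C bond formations. Join C5–C6 first by bimolecular allylation of the C6 β-hydroxy-sulfone dianion with an O-protected lavandulyl-derived (E)-allylic bromide. Then close the ring at C13–C14 by intramolecular opening of the C12–C13 epoxide with a C14 phenylsulfonyl carbanion, followed by desulfonylation.

3. **Step 19 (late SeO2 oxidation of the isopropenyl group).** The risks are competing oxidation at the C1 methine and low conversion. Fallback: replace lavandulol by an Evans-alkylation-derived C1 fragment that carries C15 as a ketal-protected methyl ketone. Unmask it late and build the acrylic acid by kinetic enol triflate formation and Pd-catalysed carbonylation (CO, H2O), before the final acetylation and desilylation.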